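The pyranone ring C is closed last, across ring A: the C3–C4 bond and the O1–C8a bond are made in one pot from an open-chain α-methoxy-β-silyloxy acid (carrying ring B, C2, O1 and C3) and a 2-fluoroaroyl chloride (carrying C4 and ring A). A nickel/photoredox decarboxylative acylation joins C3 to C4 through a mixed anhydride that loses CO2; fluoride then frees O1, which displaces fluorine at C8a. The step exploits two features: C3 carries OMe, so its radical forms easily, and the C4 ketone lies ortho to C8a, so that carbon is open to SNAr. C2 is set by an Evans glycolate aldol; C3, α to C4, should settle trans.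

Key step: step 9

Remark on labels: flavanone numbering is used (O1, C2, C3, C4, C4a, C5 to C8, C8a); ring A is the fused benzene ring, ring B the 2-aryl group, ring C the pyranone ring.
Assumption: 5-fluoro-1,2,3-trimethoxybenzene (15) is taken as a catalogue compound.

Step 1
Reactants: 1 2-methoxybenzene-1,4-diol
Product: 2 1,4-bis(benzyloxy)-2-methoxybenzene
Conditions: BnBr, K2CO3, DMF, 60 °C
Reagents that add atoms: benzyl bromide, BrCc1ccccc1
Why: Williamson ether synthesis on both phenols; benzyl is chosen because it should survive base, fluoride and the radical coupling and is removed at the end under neutral conditions.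

Step 2
Reactants: 2 1,4-bis(benzyloxy)-2-methoxybenzene
Product: 4 2,5-bis(benzyloxy)-4-methoxybenzaldehyde, via iminium salt 3 (not isolated)
Conditions: POCl3, DMF, 0 °C to 70 °C; then ice, aq. NaOH to pH 7
Reagents that add atoms: N,N-dimethylformamide, CN(C)C=O; water, O
Why: Vilsmeier–Haack formylation should go at the one unhindered position that is para to OMe and ortho to OBn, as it does with 1,2,4-trialkoxybenzenes.

Step 3
Reactants: 5 (4S)-4-benzyl-1,3-oxazolidin-2-one; 6 methoxyacetyl chloride
Product: 8 (4S)-4-benzyl-3-(methoxyacetyl)-1,3-oxazolidin-2-one, via lithium oxazolidinide 7 (not isolated)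
Conditions: n-BuLi, THF, −78 °C; then 6, −78 °C to 0 °C
Reagents that add atoms: none
Why: N-acylation of the lithiated Evans auxiliary by an acid chloride.

Step 4
Reactants: 8 (4S)-4-benzyl-3-(methoxyacetyl)-1,3-oxazolidin-2-one; 4 2,5-bis(benzyloxy)-4-methoxybenzaldehyde
Product: 11 (4S)-4-benzyl-3-{(2S,3R)-3-[2,5-bis(benzyloxy)-4-methoxyphenyl]-3-hydroxy-2-methoxypropanoyl}-1,3-oxazolidin-2-one, via boron enolate 9 (not isolated), via boron aldolate 10 (not isolated)
Conditions: Bu2BOTf, iPr2NEt, CH2Cl2, −78 °C to 0 °C; then 4, −78 °C to 0 °C; then pH 7 buffer, MeOH, 30% H2O2, 0 °C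
Reagents that add atoms: none
Why: Evans syn glycolate aldol, in which the (Z)-boron enolate reacts through a Zimmerman–Traxler chair with the auxiliary benzyl group shielding one face, should set the carbinol carbon (the later C2) as R and the α-carbon as S.

Step 5
Reactants: 11 the aldol adduct
Product: 12 (4S)-4-benzyl-3-{(2S,3R)-3-[2,5-bis(benzyloxy)-4-methoxyphenyl]-3-[(tert-butyldimethylsilyl)oxy]-2-methoxypropanoyl}-1,3-oxazolidin-2-one
Conditions: TBSOTf, 2,6-lutidine, CH2Cl2, −78 °C to 0 °C
Reagents that add atoms: tert-butyldimethylsilyl triflate, CC(C)(C)[Si](C)(C)OS(=O)(=O)C(F)(F)F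
Why: Silylation of the secondary benzylic alcohol with a silyl triflate and a hindered base masks O1 until fluoride releases it in the key step.

Step 6
Reactants: 12 the silylated imide
Product: 14 (2S,3R)-3-[2,5-bis(benzyloxy)-4-methoxyphenyl]-3-[(tert-butyldimethylsilyl)oxy]-2-methoxypropanoic acid, via peroxy acid 13 (not isolated)
Conditions: LiOH, 30% H2O2, THF/H2O, 0 °C; then aq. Na2SO3; then aq. HCl to pH 4, 0 °C
Reagents that add atoms: hydrogen peroxide, OO
Why: Hydroperoxide cleavage of the Evans imide at the exocyclic carbonyl, followed by sulfite reduction of the peracid, should free the acid without touching the stereocentres or the silyl ether.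

Step 7
Reactants: 15 5-fluoro-1,2,3-trimethoxybenzene
Product: 17 6-fluoro-2,3,4-trimethoxybenzoic acid, via aryllithium 16 (not isolated)
Conditions: n-BuLi, THF, −78 °C; then CO2, −78 °C to rt; then aq. HCl
Reagents that add atoms: carbon dioxide, O=C=O
Why: Directed ortho-lithiation at the only ring C–H, which is flanked by F and OMe, then carboxylation at −78 °C before lithium fluoride can be lost.

Step 8
Reactants: 17 6-fluoro-2,3,4-trimethoxybenzoic acid
Product: 18 6-fluoro-2,3,4-trimethoxybenzoyl chloride
Conditions: (COCl)2, cat. DMF, CH2Cl2, 0 °C to rt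
Reagents that add atoms: oxalyl chloride, O=C(Cl)C(Cl)=O
Why: Acid chloride formation with oxalyl chloride under DMF catalysis.

Step 9
Reactants: 14 the silyloxy acid; 18 6-fluoro-2,3,4-trimethoxybenzoyl chloride
Product: 23 (2R,3R)-2-[2,5-bis(benzyloxy)-4-methoxyphenyl]-3,5,6,7-tetramethoxy-2,3-dihydro-4H-chromen-4-one, via mixed anhydride 19 (not isolated), via silyloxy ketone 20 (not isolated), via hydroxy ketone 21 (not isolated), via cis-flavanone 22 (not isolated)
Conditions: DBU, 1,4-dioxane, rt; then NiCl2(MeOCH2CH2OMe) (10 mol%), 4,4'-di-tert-butyl-2,2'-bipyridine (10 mol%), Ir[dF(CF3)ppy]2(dtbbpy)PF6 (1 mol%), blue LEDs, rt; then TBAF, THF, rt to 50 °C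
Reagents that add atoms: none
Why: Carboxylate 14 is aroylated by 18 to mixed anhydride 19, zerovalent nickel inserts into its aroyl C–O bond, the photoexcited iridium catalyst oxidises the carboxylate so that CO2 is lost, and the OMe-stabilised C3 radical is captured by nickel and reductively eliminated with the aroyl group to form C3–C4 in 20 (closest known type: nickel/photoredox decarboxylative acylation of α-oxy acids through in-situ mixed anhydrides). Fluoride then desilylates O1, which attacks C8a of ring A, activated by the ortho C4 ketone, in an intramolecular SNAr (6-exo-trig addition to a Meisenheimer complex, then loss of fluoride, which can carry on the desilylation), the known closure of 2-fluoroaryl β-hydroxy ketones to chroman-4-ones. C2 keeps the R configuration of 14 because no bond to it is broken. C3 is formed without control in the radical step, but it is α to the C4 ketone, so under the basic conditions 20, 21 and cis-flavanone 22 should equilibrate through the enolate to the 2,3-trans product with both substituents equatorial. The step needs acylation at C3 only, which the silyl ether on O1 secures, displacement of fluoride and not of the C5 methoxy group, which the far better leaving group secures, and ring closure faster than retro-aldol cleavage of 21, which the intramolecular attack on an activated C–F carbon should secure. The benzyl ethers keep ring B from opening the C2–O1 bond as an ortho-quinone methide under base.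

Step 10
Reactants: 23 the dibenzyl flavanone
Product: 24 (2R,3R)-2-(2,5-dihydroxy-4-methoxyphenyl)-3,5,6,7-tetramethoxy-2,3-dihydro-4H-chromen-4-one
Conditions: H2 (1 atm), Pd/C (10%), EtOAc, rt
Reagents that add atoms: none
Why: Catalytic hydrogenolysis of the two aryl benzyl ethers under neutral conditions should leave the C4 ketone, the cyclic C2–O1 ether and both stereocentres untouched.

Compound list
1 | 2-methoxybenzene-1,4-diol | COc1cc(O)ccc1O | starting material
2 | 1,4-bis(benzyloxy)-2-methoxybenzene | COc1cc(OCc2ccccc2)ccc1OCc1ccccc1 | intermediate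
3 | N-{[2,5-bis(benzyloxy)-4-methoxyphenyl]methylidene}-N-methylmethanaminium chloride (iminium salt) | COc1cc(OCc2ccccc2)c(C=[N+](C)C)cc1OCc1ccccc1.[Cl-] | intermediate (not isolated)
4 | 2,5-bis(benzyloxy)-4-methoxybenzaldehyde | COc1cc(OCc2ccccc2)c(C=O)cc1OCc1ccccc1 | intermediate
5 | (4S)-4-benzyl-1,3-oxazolidin-2-one | O=C1N[C@@H](Cc2ccccc2)CO1 | starting material
6 | methoxyacetyl chloride | COCC(Cl)=O | starting material
7 | lithium (4S)-4-benzyl-2-oxo-1,3-oxazolidin-3-ide | [Li+].O=C1[N-][C@@H](Cc2ccccc2)CO1 | intermediate (not isolated)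
8 | (4S)-4-benzyl-3-(methoxyacetyl)-1,3-oxazolidin-2-one | COCC(=O)N1[C@@H](Cc2ccccc2)COC1=O | intermediate
9 | dibutylboron (Z)-enolate of 8 | CCCCB(CCCC)O/C(=C\OC)N1[C@@H](Cc2ccccc2)COC1=O | intermediate (not isolated)
10 | O-dibutylboryl aldolate of 11 | COc1cc(OCc2ccccc2)c([C@@H](OB(CCCC)CCCC)[C@H](OC)C(=O)N2[C@@H](Cc3ccccc3)COC2=O)cc1OCc1ccccc1 | intermediate (not isolated)
11 | (4S)-4-benzyl-3-{(2S,3R)-3-[2,5-bis(benzyloxy)-4-methoxyphenyl]-3-hydroxy-2-methoxypropanoyl}-1,3-oxazolidin-2-one | COc1cc(OCc2ccccc2)c([C@@H](O)[C@H](OC)C(=O)N2[C@@H](Cc3ccccc3)COC2=O)cc1OCc1ccccc1 | intermediate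
12 | (4S)-4-benzyl-3-{(2S,3R)-3-[2,5-bis(benzyloxy)-4-methoxyphenyl]-3-[(tert-butyldimethylsilyl)oxy]-2-methoxypropanoyl}-1,3-oxazolidin-2-one | COc1cc(OCc2ccccc2)c([C@@H](O[Si](C)(C)C(C)(C)C)[C@H](OC)C(=O)N2[C@@H](Cc3ccccc3)COC2=O)cc1OCc1ccccc1 | intermediate
13 | (2S,3R)-3-[2,5-bis(benzyloxy)-4-methoxyphenyl]-3-[(tert-butyldimethylsilyl)oxy]-2-methoxypropaneperoxoic acid | COc1cc(OCc2ccccc2)c([C@@H](O[Si](C)(C)C(C)(C)C)[C@H](OC)C(=O)OO)cc1OCc1ccccc1 | intermediate (not isolated)
14 | (2S,3R)-3-[2,5-bis(benzyloxy)-4-methoxyphenyl]-3-[(tert-butyldimethylsilyl)oxy]-2-methoxypropanoic acid | COc1cc(OCc2ccccc2)c([C@@H](O[Si](C)(C)C(C)(C)C)[C@H](OC)C(O)=O)cc1OCc1ccccc1 | intermediate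
15 | 5-fluoro-1,2,3-trimethoxybenzene | COc1cc(F)cc(OC)c1OC | starting material
16 | (6-fluoro-2,3,4-trimethoxyphenyl)lithium | [Li]c1c(F)cc(OC)c(OC)c1OC | intermediate (not isolated)
17 | 6-fluoro-2,3,4-trimethoxybenzoic acid | COc1cc(F)c(C(O)=O)c(OC)c1OC | intermediate
18 | 6-fluoro-2,3,4-trimethoxybenzoyl chloride | COc1cc(F)c(C(Cl)=O)c(OC)c1OC | intermediate
19 | mixed anhydride of 14 and 17 | COc1cc(OCc2ccccc2)c([C@@H](O[Si](C)(C)C(C)(C)C)[C@H](OC)C(=O)OC(=O)c2c(F)cc(OC)c(OC)c2OC)cc1OCc1ccccc1 | intermediate (not isolated)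
20 | (3R)-3-[2,5-bis(benzyloxy)-4-methoxyphenyl]-3-[(tert-butyldimethylsilyl)oxy]-1-(6-fluoro-2,3,4-trimethoxyphenyl)-2-methoxypropan-1-one, both C2 epimers | COc1cc(OCc2ccccc2)c([C@@H](O[Si](C)(C)C(C)(C)C)C(OC)C(=O)c2c(F)cc(OC)c(OC)c2OC)cc1OCc1ccccc1 | intermediate (not isolated)
21 | (3R)-3-[2,5-bis(benzyloxy)-4-methoxyphenyl]-1-(6-fluoro-2,3,4-trimethoxyphenyl)-3-hydroxy-2-methoxypropan-1-one, both C2 epimers | COc1cc(OCc2ccccc2)c([C@@H](O)C(OC)C(=O)c2c(F)cc(OC)c(OC)c2OC)cc1OCc1ccccc1 | intermediate (not isolated)
22 | (2R,3S)-2-[2,5-bis(benzyloxy)-4-methoxyphenyl]-3,5,6,7-tetramethoxy-2,3-dihydro-4H-chromen-4-one (2,3-cis) | COc1cc(OCc2ccccc2)c([C@H]2Oc3cc(OC)c(OC)c(OC)c3C(=O)[C@H]2OC)cc1OCc1ccccc1 | intermediate (not isolated)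
23 | (2R,3R)-2-[2,5-bis(benzyloxy)-4-methoxyphenyl]-3,5,6,7-tetramethoxy-2,3-dihydro-4H-chromen-4-one (2,3-trans) | COc1cc(OCc2ccccc2)c([C@H]2Oc3cc(OC)c(OC)c(OC)c3C(=O)[C@@H]2OC)cc1OCc1ccccc1 | intermediate
24 | (2R,3R)-2-(2,5-dihydroxy-4-methoxyphenyl)-3,5,6,7-tetramethoxy-2,3-dihydro-4H-chromen-4-one | COc1cc(O)c([C@H]2Oc3cc(OC)c(OC)c(OC)c3C(=O)[C@@H]2OC)cc1O | target

Total step count: 10
Longest linear sequence: 7 steps (steps 1, 2, 4, 5, 6, 9, 10)

Steps most likely to fail

Step 9 (key step). What may go wrong: quenching of the excited photocatalyst by the electron-rich rings A and B instead of the carboxylate; insertion of nickel on the alkanoyl side of the anhydride; at the fluoride stage, retro-aldol cleavage or β-elimination outrunning ring closure; or ring opening of the product through its C3 enolate with erosion of C2. Fallback: the two bonds would be made in separate known steps without light or nickel. It sets out from acid 14 and aryllithium 16. Acid 14 would be converted (N-hydroxyphthalimide, DIC, cat. DMAP, CH2Cl2) into the N-hydroxyphthalimide ester F1, and aryllithium 16 would be quenched with DMF to give 6-fluoro-2,3,4-trimethoxybenzaldehyde F2. An NHC-catalysed decarboxylative radical acylation of F2 with F1 (thiazolium precatalyst, Cs2CO3, DMSO, 60 °C), in which the Breslow enolate reduces the redox-active ester and the ketyl and C3 radicals combine, should give silyloxy ketone 20, now isolated. HF·pyridine in THF would then give hydroxy ketone 21, and ring closure in a separate step (K2CO3, DMF, rt) would give 23, where the route is rejoined.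

Step 10. What may go wrong: over-reduction (hydrogenolysis of the benzylic C2–O1 bond or reduction of the C4 ketone), or air oxidation of the freed hydroquinone ring B during work-up. Fallback: from 23, Lewis-acid debenzylation with BCl3 and pentamethylbenzene as cation scavenger (CH2Cl2, −78 °C, short reaction time so that the C5 methoxy group next to the ketone is spared) would give 24 directly; this fallback makes no new compound (F0).

Step 6. What may go wrong: attack of hydroperoxide at the ring carbonyl of the crowded imide, which opens the auxiliary instead of releasing the acid, or loss of the silyl group. Fallback: from 12, reductive removal of the auxiliary with LiBH4 (THF, MeOH, 0 °C) would give the primary alcohol F3. Dess–Martin oxidation would give the aldehyde F4, and Pinnick oxidation (NaClO2, NaH2PO4, 2-methyl-2-butene, t-BuOH/H2O) would return acid 14.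

Further compounds
F1 | step 9 | 1,3-dioxoisoindolin-2-yl (2S,3R)-3-[2,5-bis(benzyloxy)-4-methoxyphenyl]-3-[(tert-butyldimethylsilyl)oxy]-2-methoxypropanoate | COc1cc(OCc2ccccc2)c([C@@H](O[Si](C)(C)C(C)(C)C)[C@H](OC)C(=O)ON2C(=O)c3ccccc3C2=O)cc1OCc1ccccc1
F2 | step 9 | 6-fluoro-2,3,4-trimethoxybenzaldehyde | COc1cc(F)c(C=O)c(OC)c1OC
F0 | step 10 | none | none
F3 | step 6 | (2R,3R)-3-[2,5-bis(benzyloxy)-4-methoxyphenyl]-3-[(tert-butyldimethylsilyl)oxy]-2-methoxypropan-1-ol | COc1cc(OCc2ccccc2)c([C@@H](O[Si](C)(C)C(C)(C)C)[C@H](OC)CO)cc1OCc1ccccc1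
F4 | step 6 | (2S,3R)-3-[2,5-bis(benzyloxy)-4-methoxyphenyl]-3-[(tert-butyldimethylsilyl)oxy]-2-methoxypropanal | COc1cc(OCc2ccccc2)c([C@@H](O[Si](C)(C)C(C)(C)C)[C@H](OC)C=O)cc1OCc1ccccc1
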